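**Strategy.** Everything rests on cutting ring A at C6–C11, the bond between the spiro carbon and the gem-dimethyl carbon that lies next to the C10 bromide. In the forward sense a bromonium ion on the C10–C11 alkene of a monocyclic dienol is opened by C6 of its tetrasubstituted C6–C7 alkene. One operation forms C10–Br and C6–C11, closes ring A, sets C6 and C10 and, by loss of a C14 proton, leaves the exocyclic methylene. The precursor is an (E)-2-bromo-3-chloro-γ-bisabolen-9-ol whose ring B carries the trans-diaxial C2–Br/C3–Cl pair derived from (R)-limonene; C9 is carried as the 9R epimer and inverted after the closure.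

Key step: step 9

Remark on numbering: chamigrane locants are used throughout (C6 spiro; ring B = C1–C6 with C2–Br and C3(CH3)Cl; ring A = C6–C11 with exocyclic C14 on C7, oxygen on C9, bromine on C10, gem-dimethyl C11).

Remark on the design: a chair closure puts the C10 bromine equatorial and one C11 methyl axial, so a 9S hydroxyl would sit axial against that methyl whereas a 9R hydroxyl is equatorial; the closure is therefore run on the 9R epimer and C9 is corrected in steps 10 and 11.

Step 1
Reactants: 1 (R)-limonene
Product: 2 (1S,2S,4R)-2-bromo-1-chloro-1-methyl-4-(prop-1-en-2-yl)cyclohexane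
Conditions: NBS, Me3SiCl, CH2Cl2, −78 °C
Reagents that add atoms: N-bromosuccinimide (O=C1CCC(=O)N1Br); chlorotrimethylsilane (C[Si](C)(C)Cl)
Why: Electrophilic bromochlorination with BrCl made in the flask: the trisubstituted ring alkene is more nucleophilic than the isopropenyl group, chloride opens the bromonium ion at the tertiary carbon (Markovnikov), and only a trans-diaxial (Fürst–Plattner) opening keeps the isopropenyl group equatorial, so the limonene stereocentre sets C2 and C3 (Br trans, Cl cis to the side chain).

Step 2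
Reactants: 2 (1S,2S,4R)-2-bromo-1-chloro-1-methyl-4-(prop-1-en-2-yl)cyclohexane
Product: 4 1-[(1R,3S,4S)-3-bromo-4-chloro-4-methylcyclohexyl]ethan-1-one, via secondary ozonide 3 (not isolated)
Conditions: O3, CH2Cl2, −78 °C; then PPh3, −78 to 20 °C
Reagents that add atoms: ozone ([O-][O+]=O)
Why: Ozonolysis with reductive work-up cleaves the only remaining alkene to the methyl ketone; the alkyl halides are inert to ozone and the ring methine is not touched.

Step 3
Reactants: 4 1-[(1R,3S,4S)-3-bromo-4-chloro-4-methylcyclohexyl]ethan-1-one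
Product: 5 1-[(1R,3S,4S)-3-bromo-4-chloro-4-methyl-1-(phenylselanyl)cyclohexyl]ethan-1-one
Conditions: PhSeCl, EtOAc, 20 °C
Reagents that add atoms: benzeneselenenyl chloride (Cl[Se]c1ccccc1)
Why: Acid-promoted α-selenenylation of a ketone through its more substituted enol (the HCl released catalyses enolisation); PhSeCl attacks the exocyclic enol on the face opposite the axial C2 bromine, so selenium enters trans to bromine and marks C6 for a regiospecific elimination later.

Step 4
Reactants: 5 1-[(1R,3S,4S)-3-bromo-4-chloro-4-methyl-1-(phenylselanyl)cyclohexyl]ethan-1-one; 6 3-methylbut-2-enal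
Product: 8 (3R)-1-[(1R,3S,4S)-3-bromo-4-chloro-4-methyl-1-(phenylselanyl)cyclohexyl]-3-hydroxy-5-methylhex-4-en-1-one, via silyl enol ether 7 (not isolated)
Conditions: Me3SiOTf, Et3N, CH2Cl2, 0 °C; then 6, SiCl4, (R,R)-binaphthyldiamine-derived bisphosphoramide (5 mol %), iPr2NEt (10 mol %), CH2Cl2, −78 °C; aq. NaHCO3
Reagents that add atoms: none
Why: Mukaiyama aldol addition under Lewis-base-activated SiCl4 catalysis (Denmark aldol): C6 is quaternary so only the methyl group can be enolised, the enol silane adds 1,2 to the enal, and the catalyst enantiomer is the one chosen for Re-face addition (its antipode would be used if the facial sense is the reverse), which sets C9 as R under catalyst control.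

Step 5
Reactants: 8 (3R)-1-[(1R,3S,4S)-3-bromo-4-chloro-4-methyl-1-(phenylselanyl)cyclohexyl]-3-hydroxy-5-methylhex-4-en-1-one
Product: 10 (2S,4R)-2-[(1R,3S,4S)-3-bromo-4-chloro-4-methyl-1-(phenylselanyl)cyclohexyl]-6-methylhept-5-ene-2,4-diol, via magnesium alkoxide chelate 9 (not isolated)
Conditions: MeMgBr (3 equiv), CH2Cl2/Et2O, −78 °C; aq. NH4Cl
Reagents that add atoms: methylmagnesium bromide (C[Mg]Br)
Why: Grignard addition under 1,3-chelation control (Cram chelate model): in the six-membered chelate 9 the C10 vinyl group is equatorial and methyl attacks the ketone axially, which should give the 1,3-syn diol and set C7 as S.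

Step 6
Reactants: 10 (2S,4R)-2-[(1R,3S,4S)-3-bromo-4-chloro-4-methyl-1-(phenylselanyl)cyclohexyl]-6-methylhept-5-ene-2,4-diol
Product: 11 (2S,4R)-2-[(1R,3S,4S)-3-bromo-4-chloro-4-methyl-1-(phenylselanyl)cyclohexyl]-6-methyl-4-(triethylsilyloxy)hept-5-en-2-ol
Conditions: Et3SiCl, imidazole, DMF, 0 °C
Reagents that add atoms: chlorotriethylsilane (CC[Si](Cl)(CC)CC)
Why: Selective silylation of the secondary allylic hydroxyl; the tertiary hydroxyl next to quaternary C6 is too hindered to react and alone remains for activation.

Step 7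
Reactants: 11 (2S,4R)-2-[(1R,3S,4S)-3-bromo-4-chloro-4-methyl-1-(phenylselanyl)cyclohexyl]-6-methyl-4-(triethylsilyloxy)hept-5-en-2-ol
Product: 13 triethyl{[(4R,6E)-6-[(3S,4S)-3-bromo-4-chloro-4-methylcyclohexylidene]-2-methylhept-2-en-4-yl]oxy}silane, via chlorosulfite 12 (not isolated)
Conditions: SOCl2, Et3N, cyclohexene (excess, scavenger), CH2Cl2, −78 to 0 °C
Reagents that add atoms: none
Why: Reductive elimination of a β-hydroxy selenide (Krief–Reich olefin synthesis): the tertiary chlorosulfite leaves with backside participation of selenium and chloride then removes the selenium, a stereospecific anti elimination confined to C6–C7; with selenium trans to bromine and the 7S centre the anti-periplanar arrangement places C8 cis to C5, so only the E alkene can form, and cyclohexene traps the PhSeCl released.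

Step 8
Reactants: 13 triethyl{[(4R,6E)-6-[(3S,4S)-3-bromo-4-chloro-4-methylcyclohexylidene]-2-methylhept-2-en-4-yl]oxy}silane
Product: 14 (4R,6E)-6-[(3S,4S)-3-bromo-4-chloro-4-methylcyclohexylidene]-2-methylhept-2-en-4-ol
Conditions: HF·pyridine, pyridine, THF, 0 °C
Reagents that add atoms: none
Why: Fluoride-induced cleavage of the silyl ether under buffered conditions; the halides and both alkenes are stable to it.

Step 9
Reactants: 14 (4R,6E)-6-[(3S,4S)-3-bromo-4-chloro-4-methylcyclohexylidene]-2-methylhept-2-en-4-ol
Product: 17 (2S,3S,6R,9R,10R)-2,10-dibromo-3-chlorochamigr-7(14)-en-9-ol, via bromonium ion 15 (not isolated), via tertiary C7 cation 16 (not isolated)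
Conditions: bromoperoxidase (chosen by screening to give 17; vanadate cofactor, no free vanadate added), KBr, H2O2 (1.0 equiv, syringe pump), MES buffer pH 6.3/t-BuOH 3:2, 23 °C, dark
Reagents that add atoms: potassium bromide ([K+].[Br-])
Why: Proposed new method: the peroxidase oxidises bromide with H2O2 to an enzyme-held Br+ donor that brominates the C10–C11 alkene of 14, C6 of the C6–C7 alkene opens the bromonium ion at C11, and the C7 cation sheds a C14 proton, so C10–Br, C6–C11, ring A and the exocyclic methylene form together. The closest known reactions are the bromoperoxidase-mediated bromocyclisation of acyclic terpene alcohols such as nerolidol and reagent-induced bromonium polyene cyclisations; a spiro closure onto the tetrasubstituted alkene of a halogenated bisabolenol has not been shown. Ring A closes in the 6-endo mode at the bromonium ion through a chair in which anti addition across C10–C11 places bromine equatorial. C10 is controlled by C9: the 9R hydroxyl takes the equatorial site, away from the C11 methyl that turns axial (allylic 1,3-strain), which fixes the face that receives bromine and gives 10R, trans to oxygen. C6 is controlled by ring B, whose axial C2 bromine shields the axial face so that C11 bonds equatorially, cis to chlorine (6R); the E geometry (C1 trans to C8, hence equatorial on ring A) makes this the same chair as the one preferred by C9. The step needs site selectivity for C10–C11 over the more electron-rich C6–C7 alkene, for which the substrate offers only steric shielding by ring B and the inductive pull of the homoallylic C2 bromine, and loss of a C14 rather than a C8 proton, favoured by the C9 oxygen; both are the open points of the route.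

Step 10
Reactants: 17 (2S,3S,6R,9R,10R)-2,10-dibromo-3-chlorochamigr-7(14)-en-9-ol
Product: 18 (2S,3S,6R,10R)-2,10-dibromo-3-chlorochamigr-7(14)-en-9-one
Conditions: Dess–Martin periodinane, NaHCO3, CH2Cl2, 0 to 20 °C
Reagents that add atoms: none
Why: Dess–Martin oxidation of the secondary alcohol under bicarbonate buffer, which avoids enolisation of the α-bromo β,γ-unsaturated ketone (no epimerisation at C10, no migration of the exocyclic alkene); the step erases C9.

Step 11
Reactants: 18 (2S,3S,6R,10R)-2,10-dibromo-3-chlorochamigr-7(14)-en-9-one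
Product: 19 (2S,3S,6R,9S,10R)-2,10-dibromo-3-chlorochamigr-7(14)-en-9-ol
Conditions: iBu2AlH, CH2Cl2, −78 °C; aq. KNaC4H4O6
Reagents that add atoms: none
Why: Hydride reduction of a cyclohexanone: axial approach is blocked by the axial C11 methyl, so hydride should enter equatorially and leave the hydroxyl axial, cis to the equatorial C10 bromine, which sets C9 as S; the cis bromohydrin cannot close to an epoxide.

**Compound list**

1 | (R)-limonene, (4R)-1-methyl-4-(prop-1-en-2-yl)cyclohex-1-ene | CC1=CC[C@@H](CC1)C(C)=C | starting material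
2 | (1S,2S,4R)-2-bromo-1-chloro-1-methyl-4-(prop-1-en-2-yl)cyclohexane (Br and Cl trans-diaxial) | CC(=C)[C@@H]1CC[C@](C)(Cl)[C@@H](Br)C1 | intermediate
3 | 3-[(1R,3S,4S)-3-bromo-4-chloro-4-methylcyclohexyl]-3-methyl-1,2,4-trioxolane (secondary ozonide, both epimers at the trioxolane carbon) | CC1(OCOO1)[C@@H]2CC[C@](C)(Cl)[C@@H](Br)C2 | intermediate (not isolated)
4 | 1-[(1R,3S,4S)-3-bromo-4-chloro-4-methylcyclohexyl]ethan-1-one | CC(=O)[C@@H]1CC[C@](C)(Cl)[C@@H](Br)C1 | intermediate
5 | 1-[(1R,3S,4S)-3-bromo-4-chloro-4-methyl-1-(phenylselanyl)cyclohexyl]ethan-1-one (Se trans to Br, cis to Cl) | CC(=O)[C@@]1([Se]c2ccccc2)CC[C@](C)(Cl)[C@@H](Br)C1 | intermediate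
6 | 3-methylbut-2-enal | CC(C)=CC=O | starting material
7 | ({1-[(1R,3S,4S)-3-bromo-4-chloro-4-methyl-1-(phenylselanyl)cyclohexyl]ethenyl}oxy)trimethylsilane | C=C(O[Si](C)(C)C)[C@@]1([Se]c2ccccc2)CC[C@](C)(Cl)[C@@H](Br)C1 | intermediate (not isolated)
8 | (3R)-1-[(1R,3S,4S)-3-bromo-4-chloro-4-methyl-1-(phenylselanyl)cyclohexyl]-3-hydroxy-5-methylhex-4-en-1-one | CC(C)=C[C@H](O)CC(=O)[C@@]1([Se]c2ccccc2)CC[C@](C)(Cl)[C@@H](Br)C1 | intermediate
9 | bromomagnesium alkoxide of 8 (six-membered chelate to the ketone) | CC(C)=C[C@H](O[Mg]Br)CC(=O)[C@@]1([Se]c2ccccc2)CC[C@](C)(Cl)[C@@H](Br)C1 | intermediate (not isolated)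
10 | (2S,4R)-2-[(1R,3S,4S)-3-bromo-4-chloro-4-methyl-1-(phenylselanyl)cyclohexyl]-6-methylhept-5-ene-2,4-diol (1,3-syn) | CC(C)=C[C@H](O)C[C@](C)(O)[C@@]1([Se]c2ccccc2)CC[C@](C)(Cl)[C@@H](Br)C1 | intermediate
11 | (2S,4R)-2-[(1R,3S,4S)-3-bromo-4-chloro-4-methyl-1-(phenylselanyl)cyclohexyl]-6-methyl-4-(triethylsilyloxy)hept-5-en-2-ol | CC(C)=C[C@H](O[Si](CC)(CC)CC)C[C@](C)(O)[C@@]1([Se]c2ccccc2)CC[C@](C)(Cl)[C@@H](Br)C1 | intermediate
12 | chlorosulfite of the tertiary hydroxyl of 11 | CC(C)=C[C@H](O[Si](CC)(CC)CC)C[C@](C)(OS(=O)Cl)[C@@]1([Se]c2ccccc2)CC[C@](C)(Cl)[C@@H](Br)C1 | intermediate (not isolated)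
13 | triethyl{[(4R,6E)-6-[(3S,4S)-3-bromo-4-chloro-4-methylcyclohexylidene]-2-methylhept-2-en-4-yl]oxy}silane | CC(C)=C[C@H](O[Si](CC)(CC)CC)C/C(C)=C1\CC[C@](C)(Cl)[C@@H](Br)C1 | intermediate
14 | (4R,6E)-6-[(3S,4S)-3-bromo-4-chloro-4-methylcyclohexylidene]-2-methylhept-2-en-4-ol, i.e. (E,2S,3S,9R)-2-bromo-3-chloro-γ-bisabolen-9-ol with C8 cis to C5 | CC(C)=C[C@H](O)C/C(C)=C1\CC[C@](C)(Cl)[C@@H](Br)C1 | intermediate
15 | 10,11-bromonium ion of 14 | CC1(C)[Br+][C@H]1[C@H](O)C/C(C)=C2\CC[C@](C)(Cl)[C@@H](Br)C2 | intermediate (not isolated)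
16 | spirocyclic tertiary cation at C7 | C[C+]1C[C@@H](O)[C@H](Br)C(C)(C)[C@@]12CC[C@](C)(Cl)[C@@H](Br)C2 | intermediate (not isolated)
17 | (2S,3S,6R,9R,10R)-2,10-dibromo-3-chlorochamigr-7(14)-en-9-ol (9-epimer of the target, Br and OH trans-diequatorial) | C=C1C[C@@H](O)[C@H](Br)C(C)(C)[C@@]12CC[C@](C)(Cl)[C@@H](Br)C2 | intermediate
18 | (2S,3S,6R,10R)-2,10-dibromo-3-chlorochamigr-7(14)-en-9-one | C=C1CC(=O)[C@H](Br)C(C)(C)[C@@]12CC[C@](C)(Cl)[C@@H](Br)C2 | intermediate
19 | (2S,3S,6R,9S,10R)-2,10-dibromo-3-chlorochamigr-7(14)-en-9-ol | C=C1C[C@H](O)[C@H](Br)C(C)(C)[C@@]12CC[C@](C)(Cl)[C@@H](Br)C2 | target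

**Step count.** Total: 11 steps. Longest linear sequence: 11 steps from 1 (compound 6 enters at step 4).

**Steps most likely to fail**

Step 9 (labelled step). What may go wrong: bromine transfer to the C6–C7 alkene, followed by 5-endo bromoetherification by the C9 hydroxyl or allylic bromination; capture of the bromonium ion or of the C7 cation by water; loss of a C8 instead of a C14 proton.

Step 3. What may go wrong: selenenylation at the methyl group, attack on the face syn to bromine, or slow enolisation toward the hindered ring carbon. The fallback sets out from 4 and returns at 5. Ac2O with catalytic HClO4 in EtOAc at 20 °C converts 4 under thermodynamic control into the more substituted enol acetate 1-[(3S,4S)-3-bromo-4-chloro-4-methylcyclohexylidene]ethyl acetate F1 (E/Z mixture, both converge). PhSeBr/AgOCOCF3 in CH2Cl2 at −78 °C then delivers selenium regiospecifically to the ring carbon and gives 5.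

Step 5. What may go wrong: poor facial selectivity at C7 through competing non-chelated addition, attack of the Grignard reagent at selenium, or retro-aldol cleavage of the magnesium aldolate. The fallback sets out from 5 and returns at 10, and builds the tertiary carbinol first. The lithium enolate of 4-methylpent-3-en-2-one (LiN(iPr)2, THF, −78 °C) adds to ketone 5 to give the tertiary aldol (6S)-6-[(1R,3S,4S)-3-bromo-4-chloro-4-methyl-1-(phenylselanyl)cyclohexyl]-6-hydroxy-2-methylhept-2-en-4-one F2, separated by chromatography from its C7 epimer (which is returned to 5 by base-induced retro-aldol). Narasaka–Prasad reduction of F2 (Et2BOMe, NaBH4, THF/MeOH, −78 °C) delivers hydride externally to the boron chelate, sets C9 1,3-syn to C7 and gives 10.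

**Further compounds**

F1 | step 3 | 1-[(3S,4S)-3-bromo-4-chloro-4-methylcyclohexylidene]ethyl acetate (E/Z mixture) | CC(OC(C)=O)=C1CC[C@](C)(Cl)[C@@H](Br)C1
F2 | step 5 | (6S)-6-[(1R,3S,4S)-3-bromo-4-chloro-4-methyl-1-(phenylselanyl)cyclohexyl]-6-hydroxy-2-methylhept-2-en-4-one | CC(C)=CC(=O)C[C@](C)(O)[C@@]1([Se]c2ccccc2)CC[C@](C)(Cl)[C@@H](Br)C1
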